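Leftover reagent was where I started when you asked for a quick number and guessed that slowly feeding either partner would help about equally: the charges left 20.0 mM of it, dormant form counted, once the starting material had reacted.

in all of them: time 6.0 min

| run | starting material | reagent | remark |
|---|---|---|---|
| teal | 10 mM | 30.0 mM | everything together at the start |
| violet | 10 mM | 30.0 mM (fed, over 5.0 min) | all else is in the flask from the start; the feed brings no volume worth counting |
| ochre | 10 mM (fed, over 30 s) | 30.0 mM | all else is in the flask from the start; the feed brings no volume worth counting |
| blue | 10 mM (fed, over 5.0 min) | 30.0 mM | all else is in the flask from the start; the feed brings no volume worth counting |

    starting material + single product ⇌ idle adduct, settled at all times (K1 = 66 M⁻¹)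
    reagent ⇌ dormant form (K2 = 0.44, k2 = 0.21 s⁻¹)
    reagent + single product → bis adduct (k3 = 0.098 M⁻¹ s⁻¹)
    starting material + reagent → single product (k4 = 3.3 M⁻¹ s⁻¹)

- which flask leads in share of single product in single product plus bis adduct ("all alike" within 1.5 percentage points) (teal / violet / ochre / blue / all alike)
- share of single product in single product plus bis adduct at the end, teal
- share of single product in single product plus bis adduct at the end, violet
- share of single product in single product plus bis adduct at the end, ochre
- share of single product in single product plus bis adduct at the end, blue

- percentages count the starting material that a species holds: one idle adduct counts as two
- single product is meant together with its idle adduct
- in an amount of single product, one idle adduct counts as one single product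
- run time (teal): 6.0 min

I solved the two ends and joined them. At the early end, in teal, reagent balanced with its dormant form with a relaxation half-life of 1.01 s, sooner than the 0.12 min half-life of starting material with reagent as charged, so I took 69.4% of the pool of reagent and dormant form as active reagent. The constant of the first addition stood above that of the second by a selectivity factor of 33.7, so I let the starting material react first, and I put the mean birth of single product at 14.5 s.

At the late end, which I reckoned with the whole 10 mM of starting material turned into single product, each bis adduct removed one single product and one reagent, so the pool stayed 10.0 mM above the single product. The ratio r of single product to pool then fell exponentially from 0.500, at what I called the thinning rate, the second addition's constant times that excess times the active fraction, 0.0408 min⁻¹. The share was r/(1−r) times the excess over the charge of starting material.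

Teal had 5.76 min of exposure, which gave 65.4%. Ochre's mean feed wait left 5.51 min and 66.5%; blue's left 3.26 min and 77.8%. In violet the amount fed matched the charge of starting material after 1.67 min, and I counted the stretch from there to the end of the feed as half its length in exposure, adding the 1.00 min after the feed: 2.67 min and 81.3%. So I committed to violet, ahead of blue by 3.5 percentage points, against your hunch.

The forecast, holding that “the share depends mainly on how long single product sits with free reagent”, named violet, with 66% for teal, 82% for violet, 65.7% for ochre and 74.5% for blue.

The simulation gave 66.0% for teal, 81.3% for violet, 67.1% for ochre and 77.1% for blue, so violet led blue by 4.2 points. Teal ran 0.60 points above my figure, and blue 0.70 points below it. I applied the same thinning rate to teal read at 25 min, where the charges were unchanged: an exposure of 24.8 min gave 22.2%. That teal reading showed 22.4%, with the bis adduct holding 77.6% of the starting material charged.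

The numbers of this flask stand for no real mixture, and the outcome is calculated.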